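**Retrosynthetic overview**
- The strategy rests on the α-ketol of ring C: the C4 ketone sits next to the fully substituted C3 that carries the hydroxyl and the ring B aryl group. The C3–C4 bond is therefore cut as a carbene-catalysed intramolecular aldehyde-to-ketone benzoin, which also sets the only stereocentre.
- The benzoin substrate is a keto-ether in which rings A and B are linked through O1–C2. It comes from O-alkylation of a bis-MOM phloroglucinaldehyde with an aryl α-chloroketone.
- The α-chloroketone comes from 1-bromo-2,4-dimethoxybenzene: metalation between the two methoxy groups and prenylation, then bromine–lithium exchange and Weinreb acylation.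
- Ring order: rings A and B are bought intact, ring C is closed by the benzoin reaction, and removal of the two MOM groups ends the route.

Key step: step 5

Remark on the chemistry: the antipode of the triazolium precatalyst named in step 5 is assumed, by analogy with related 3-hydroxychroman-4-one closures, to direct attack to the Si face of the ketone. The mirror-image salt is equally available and would be used if chiroptical comparison shows the opposite sense.

**Step 1**
Reactants: 1 1-bromo-2,4-dimethoxybenzene; 2 prenyl bromide (1-bromo-3-methylbut-2-ene)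
Product: 5 1-bromo-2,4-dimethoxy-3-(3-methylbut-2-en-1-yl)benzene, via bromoaryllithium 3 (not isolated), via arylcopper 4 (not isolated)
Conditions: LiN(i-Pr)2 (commercial solution, 1.1 equiv), THF, −78 °C; CuBr·SMe2 (1.0 equiv), −78 to −40 °C; 2 (1.3 equiv), −78 to 0 °C; aq. NH4Cl
Reagents that add atoms: none
Why: Deprotonation by the amide base at C3, the most acidic ring position because it is flanked by both methoxy groups and acidified inductively by the bromine, followed by transmetalation to the arylcopper and SN2 allylation at the primary carbon of the allylic bromide, should place the prenyl group between the two methoxy groups without touching the C–Br bond (directed ortho-metalation and copper-mediated allylation).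

**Step 2**
Reactants: 5 1-bromo-2,4-dimethoxy-3-(3-methylbut-2-en-1-yl)benzene; 6 2-chloro-N-methoxy-N-methylacetamide
Product: 9 2-chloro-1-[2,4-dimethoxy-3-(3-methylbut-2-en-1-yl)phenyl]ethan-1-one, via prenylated aryllithium 7 (not isolated), via lithium hemiaminal alkoxide 8 (not isolated)
Conditions: n-BuLi (1.05 equiv), THF, −78 °C, 20 min; 6 (1.2 equiv), −78 to −40 °C; 1 M aq. HCl quench
Reagents that add atoms: none
Why: Bromine–lithium exchange is faster than any deprotonation at −78 °C, and the aryllithium adds to the Weinreb amide to give a chelated tetrahedral alkoxide that resists over-addition until acidic work-up releases the α-chloroketone (Weinreb ketone synthesis), so no electrophilic halogenation is run in the presence of the prenyl alkene.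

**Step 3**
Reactants: 10 2,4,6-trihydroxybenzaldehyde
Product: 11 2-hydroxy-4,6-bis(methoxymethoxy)benzaldehyde
Conditions: MOMCl (2.2 equiv), i-Pr2NEt (3 equiv), CH2Cl2, 0 °C to rt
Reagents that add atoms: chloromethyl methyl ether (MOMCl), COCCl
Why: The para hydroxyl and one of the two equivalent ortho hydroxyls are alkylated first, after which the remaining ortho hydroxyl is held in a hydrogen bond to the formyl oxygen and reacts much more slowly, so two equivalents of MOMCl with a hindered amine should stop at the bis-ether (selective acetal protection of a phenol).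

**Step 4**
Reactants: 9 2-chloro-1-[2,4-dimethoxy-3-(3-methylbut-2-en-1-yl)phenyl]ethan-1-one; 11 2-hydroxy-4,6-bis(methoxymethoxy)benzaldehyde
Product: 12 2-{2-[2,4-dimethoxy-3-(3-methylbut-2-en-1-yl)phenyl]-2-oxoethoxy}-4,6-bis(methoxymethoxy)benzaldehyde
Conditions: K2CO3 (1.5 equiv), DMF, rt, 2–4 h, work-up as soon as 9 is consumed
Reagents that add atoms: none
Why: The phenoxide displaces chloride from the activated α-chloroketone in a Williamson ether synthesis, and the mild carbonate base, ambient temperature and short contact time, together with the hindered electron-rich aldehyde, should hold back the follow-up aldol condensation to a 2-aroylbenzofuran.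

**Step 5**
Reactants: 12 2-{2-[2,4-dimethoxy-3-(3-methylbut-2-en-1-yl)phenyl]-2-oxoethoxy}-4,6-bis(methoxymethoxy)benzaldehyde
Product: 13 (3R)-3-[2,4-dimethoxy-3-(3-methylbut-2-en-1-yl)phenyl]-3-hydroxy-5,7-bis(methoxymethoxy)-2,3-dihydro-4H-chromen-4-one
Conditions: (5aR,10bS)-2-(pentafluorophenyl)-5a,10b-dihydro-4H,6H-indeno[2,1-b][1,2,4]triazolo[4,3-d][1,4]oxazin-2-ium tetrafluoroborate (20 mol%), Et3N (20 mol%), toluene, rt, argon
Reagents that add atoms: none
Why: Deprotonation of the triazolium salt gives the carbene, which adds to the formyl group of 12 and after proton transfer forms the Breslow enaminol, an acyl-anion equivalent at the future C4; this carbon attacks the tethered aryl ketone (future C3), and collapse of the adduct releases the carbene and the α-ketol. The closest known reaction type is the enantioselective triazolylidene-catalysed intramolecular crossed aldehyde–ketone benzoin of 2-(2-oxoalkoxy)benzaldehydes to 3-hydroxychroman-4-ones. Ring C is closed in a 6-exo-trig mode, the O1–C2 tether holding the ketone carbonyl within reach of the Breslow carbon. The C3 stereocentre is set by the chiral indane-fused triazolylidene, which must deliver the acyl carbon to the Si face of the ketone (priorities O > CH2O > aryl) to give the (R) configuration. Chemoselectivity is secured because only the aldehyde can form the acyl-anion equivalent and only the ketone can accept it, and because a catalytic tertiary amine at ambient temperature is too weak to drive aldol condensation of the O–CH2–C(=O) methylene onto the aldehyde. The prenyl alkene, the methyl ethers and the MOM ethers are inert to the carbene and the base, and the chelated, fully substituted product should not revert.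

**Step 6**
Reactants: 13 (3R)-3-[2,4-dimethoxy-3-(3-methylbut-2-en-1-yl)phenyl]-3-hydroxy-5,7-bis(methoxymethoxy)-2,3-dihydro-4H-chromen-4-one
Product: 14 (3R)-3-[2,4-dimethoxy-3-(3-methylbut-2-en-1-yl)phenyl]-3,5,7-trihydroxy-2,3-dihydro-4H-chromen-4-one (target)
Conditions: 3 M aq. HCl, MeOH, rt to 40 °C, stopped as soon as the mono-MOM intermediate is consumed
Reagents that add atoms: none
Why: Acid-catalysed acetal exchange with methanol cleaves both aryl MOM ethers while the methyl ethers stay inert, the prenyl group has no neighbouring free phenol to cyclise onto, and C3 cannot epimerise because it bears no hydrogen and ionisation next to the carbonyl is disfavoured (MOM ether deprotection).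

**Compound list**
1 | 1-bromo-2,4-dimethoxybenzene | COc1ccc(Br)c(OC)c1 | starting material
2 | prenyl bromide (1-bromo-3-methylbut-2-ene) | CC(C)=CCBr | starting material
3 | (3-bromo-2,6-dimethoxyphenyl)lithium | COc1ccc(Br)c(OC)c1[Li] | intermediate
4 | (3-bromo-2,6-dimethoxyphenyl)copper | COc1ccc(Br)c(OC)c1[Cu] | intermediate
5 | 1-bromo-2,4-dimethoxy-3-(3-methylbut-2-en-1-yl)benzene | COc1ccc(Br)c(OC)c1CC=C(C)C | intermediate
6 | 2-chloro-N-methoxy-N-methylacetamide | CON(C)C(=O)CCl | starting material
7 | [2,4-dimethoxy-3-(3-methylbut-2-en-1-yl)phenyl]lithium | COc1ccc([Li])c(OC)c1CC=C(C)C | intermediate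
8 | lithium 2-chloro-1-[2,4-dimethoxy-3-(3-methylbut-2-en-1-yl)phenyl]-1-[methoxy(methyl)amino]ethan-1-olate (racemic) | COc1ccc(C(O[Li])(CCl)N(C)OC)c(OC)c1CC=C(C)C | intermediate
9 | 2-chloro-1-[2,4-dimethoxy-3-(3-methylbut-2-en-1-yl)phenyl]ethan-1-one | COc1ccc(C(=O)CCl)c(OC)c1CC=C(C)C | intermediate
10 | 2,4,6-trihydroxybenzaldehyde | O=Cc1c(O)cc(O)cc1O | starting material
11 | 2-hydroxy-4,6-bis(methoxymethoxy)benzaldehyde | COCOc1cc(O)c(C=O)c(OCOC)c1 | intermediate
12 | 2-{2-[2,4-dimethoxy-3-(3-methylbut-2-en-1-yl)phenyl]-2-oxoethoxy}-4,6-bis(methoxymethoxy)benzaldehyde | COc1ccc(C(=O)COc2cc(OCOC)cc(OCOC)c2C=O)c(OC)c1CC=C(C)C | intermediate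
13 | (3R)-3-[2,4-dimethoxy-3-(3-methylbut-2-en-1-yl)phenyl]-3-hydroxy-5,7-bis(methoxymethoxy)-2,3-dihydro-4H-chromen-4-one | COc1ccc([C@@]2(O)COc3cc(OCOC)cc(OCOC)c3C2=O)c(OC)c1CC=C(C)C | intermediate
14 | (3R)-3-[2,4-dimethoxy-3-(3-methylbut-2-en-1-yl)phenyl]-3,5,7-trihydroxy-2,3-dihydro-4H-chromen-4-one | COc1ccc([C@@]2(O)COc3cc(O)cc(O)c3C2=O)c(OC)c1CC=C(C)C | target

**Totals**
Total step count: 6
Longest linear sequence: 5 steps (steps 1, 2, 4, 5, 6)

**Steps most likely to fail**

Step 5. The aldehyde is flanked by two ortho oxygen substituents and is electron-rich, so formation of the Breslow intermediate may be slow. The ortho-methoxy aryl ketone may also be discriminated poorly by the bulky chiral carbene, giving low enantiofacial selectivity, and prolonged exposure to base could open the aldol pathway. The fallback sets out from 12 and closes the ring without asymmetric induction, using the small achiral precatalyst 3-benzyl-5-(2-hydroxyethyl)-4-methylthiazolium chloride with Et3N in warm ethanol. This should give the racemic ketol, that is 13 together with its mirror image (3S)-3-[2,4-dimethoxy-3-(3-methylbut-2-en-1-yl)phenyl]-3-hydroxy-5,7-bis(methoxymethoxy)-2,3-dihydro-4H-chromen-4-one F1. The enantiomers would be separated by preparative HPLC on a cellulose tris(3,5-dimethylphenylcarbamate) stationary phase, and the route is rejoined at 13.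

Step 1. Deprotonation of the bromoarene may be incomplete or may be accompanied by bromine migration between aryllithium and unreacted bromide (halogen dance), and part of the allylation could go through SN2' attack to the reverse-prenyl isomer. The fallback sets out from 2 and moves the bromination to after the prenylation. Commercial 1,3-dimethoxybenzene is lithiated at C2 with n-BuLi (THF, 0 °C to rt) to (2,6-dimethoxyphenyl)lithium F2, which is alkylated with 2 to give 1,3-dimethoxy-2-(3-methylbut-2-en-1-yl)benzene F3. The highly activated ring is then monobrominated at the position ortho to one methoxy group and para to the other with NBS (1.0 equiv) in MeCN at −20 °C, where ring substitution should outrun attack on the alkene. The route is rejoined at 5.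

Step 6. While the slower 7-O-MOM group is still being cleaved, the acid may start to ionise the tertiary benzylic ketol with loss of water to the isoflavone, or add HCl or methanol across the prenyl double bond. The fallback replaces the acid-labile acetals by allyl ethers and sets out from 10. Allyl bromide (2.1 equiv) and K2CO3 in acetone should give 4,6-bis(allyloxy)-2-hydroxybenzaldehyde F4. Alkylation with 9 as in step 4 gives 2-{2-[2,4-dimethoxy-3-(3-methylbut-2-en-1-yl)phenyl]-2-oxoethoxy}-4,6-bis(allyloxy)benzaldehyde F5. The benzoin closure as in step 5 gives (3R)-5,7-bis(allyloxy)-3-[2,4-dimethoxy-3-(3-methylbut-2-en-1-yl)phenyl]-3-hydroxy-2,3-dihydro-4H-chromen-4-one F6. Both allyl groups are then transferred to morpholine with catalytic Pd(PPh3)4 in THF at rt under neutral conditions, and the route is rejoined at 14.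

**Further compounds**
F1 | step 5 | (3S)-3-[2,4-dimethoxy-3-(3-methylbut-2-en-1-yl)phenyl]-3-hydroxy-5,7-bis(methoxymethoxy)-2,3-dihydro-4H-chromen-4-one | COc1ccc([C@]2(O)COc3cc(OCOC)cc(OCOC)c3C2=O)c(OC)c1CC=C(C)C
F2 | step 1 | (2,6-dimethoxyphenyl)lithium | COc1cccc(OC)c1[Li]
F3 | step 1 | 1,3-dimethoxy-2-(3-methylbut-2-en-1-yl)benzene | COc1cccc(OC)c1CC=C(C)C
F4 | step 6 | 4,6-bis(allyloxy)-2-hydroxybenzaldehyde | C=CCOc1cc(O)c(C=O)c(OCC=C)c1
F5 | step 6 | 2-{2-[2,4-dimethoxy-3-(3-methylbut-2-en-1-yl)phenyl]-2-oxoethoxy}-4,6-bis(allyloxy)benzaldehyde | COc1ccc(C(=O)COc2cc(OCC=C)cc(OCC=C)c2C=O)c(OC)c1CC=C(C)C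
F6 | step 6 | (3R)-5,7-bis(allyloxy)-3-[2,4-dimethoxy-3-(3-methylbut-2-en-1-yl)phenyl]-3-hydroxy-2,3-dihydro-4H-chromen-4-one | COc1ccc([C@@]2(O)COc3cc(OCC=C)cc(OCC=C)c3C2=O)c(OC)c1CC=C(C)C
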